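(The numbers in the tables are simulated for an exercise; the scatter is artificial.)

- −10.0 µM: that was the catalyst margin of the east flask, free catalyst charged minus impurity charged.

all flasks: starting material 0.0010 M; gas phase 0.058 mM (held); free catalyst 25 µM

| run | impurity | remark | time |
|---|---|---|---|
| east | 35 µM | the very flask that is asked about, followed so far |  |
| south | 18 µM | run made earlier |  |
| flask | 35 µM |  | 4.0 min |

- east (time / s: target / %): 10.0: 9.1; 25.0: 10.1; 40.0: 8.6; 60.0: 9.5; 90.0: 7.5
- south (time / min: target / %): 0.250: 21.4; 0.667: 43.6; 1.33: 60.3; 2.00: 64.5; 3.00: 56.8

(standard deviation of a reading: 1 percentage point)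

- at the start none of the gas phase is in solution

- eta: doubling the transfer coefficient of the gas phase, all else as stated
- zeta: doubling the amount of free catalyst, all else as stated
- beta: doubling the saturation concentration of gas phase, all else as stated

* amount of target at 4.0 min, in percent of the starting material charged
* the change that raises the amount of target at 4.0 min, in percent of the starting material charged most ("none" if none brings more than 2 percentage points) (eta / zeta / beta / none)
* amount of target at 4.0 min, in percent of the starting material charged, after eta

- I assumed that one impurity takes one free catalyst. That made free catalyst the limiting reagent of the poisoning in the east flask.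
- I began with two extremes. If the catalyst died at the first instant, the east flask held no target.
- At the other extreme, free catalyst outlasted the impurity and kept working. The south run stood on that side, with a margin of 7.00 µM, and its target read 64.5% at 2.00 min.
- The east readings lay between these extremes. Target read 9.1% at 10.0 s and then stopped rising, so I took it as a burst that ended when the free catalyst was used up, with 10.0 µM of impurity over.
- After the burst I expected a slow loss. East target read 10.1% at 25.0 s and 7.5% at 90.0 s, a rough rate of 0.275 min⁻¹ given the scatter. Carried to the asked time, that gave me 3.77%.
- Doubling the free catalyst lifted the margin to 15.0 µM, more than the south run's. Eta and beta left it at −10.0 µM, so I chose zeta.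
- The forecast gave 8.5%, chose beta and put eta at 11%, on the ground that “the catalyst is apparently poisoned within seconds”. My figure was lower, and my choice differed.

    gas phase ⇌ dissolved gas, rate k1*(csat - [dissolved gas]) (kL = 0.460 s⁻¹)
    target ⇌ isomer of the product (K = 25.0, k = 0.00450 s⁻¹)
    starting material + dissolved gas + free catalyst → free catalyst + target (k = 6.20 × 10⁷ M⁻² s⁻¹)
    free catalyst + impurity → spent catalyst (k = 16000 M⁻¹ s⁻¹)

- The flask gave 4.11%, and zeta won with 37 percentage points against 3.7 points for beta; eta gave 5.40%. At 4.00 min the isomer of the product held 7.24%. In size, the margin of −10.0 µM is 28.6% of the impurity charge, and 29% of that charge stood at 4.00 min. A neighbour flask with 2.1 × 10⁻⁵ M of impurity had a margin of 4.00 µM, which is 16.0% of the catalyst charge. At 4.00 min it held 46.5% of target and 16.0% of free catalyst.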